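**Plan** (labdane numbering: ring stereocentres C4, C5, C8, C9, C10; chain stereocentre C13; C18 = OCH2 on C4; C15 = OCH2 of the chain)
1. Retrosynthetic cuts, in order: the O15–malonyl and O18–senecioyl ester bonds; C11–C12 (sulfone alkylation by a C12–C15 iodide); C8–C9 (ring B, reductive ketyl–vinyl sulfone cyclisation); C9–C10 and C10–CH3 (enolate alkenylation and methylation); ring A across C3–C4 and C5–C10 (Diels–Alder).
2. Forward: ring A arises first from an (E)-enal (C4, C5, C18, C6–C8, C17) and a chiral 1-amino-3-siloxy diene (C1–C3, C10). The C1 carbonyl of the resulting enone is used to build the C10 quaternary centre and is then removed. Ring B is closed by the key step, and the C12–C16 chain and the two esters follow.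
3. Feature that makes the key event possible: a methyl ketone (C8) on the C5 arm and the β-carbon (C9) of a vinyl sulfone on the neighbouring quaternary C10, trans on ring A, so that a C8 ketyl closes the six-membered ring B on C9.
4. Stereochemistry: C4 and C5 from the cycloaddition (relative from the (E)-geometry of the enal, absolute from a C2-symmetric pyrrolidine auxiliary on the diene); C10 by alkylation anti to the C5 chain; C8 and C9 together in the key step by relay from C5 and C10; C13 bought as (4R)-4-methyloxolan-2-one.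
5. Helpers taken out later: the phenylsulfonyl group (activates C9=C11, then carries the carbanion for C11–C12, removed with Na/Hg); the C1 carbonyl (removed through its tosylhydrazone); the C1=C2 alkene and the benzyl ether (one hydrogenation).

Key step: step 10

Assumption: the (2S,5S)-auxiliary on the diene is taken to direct the enal to the face that gives the (4R,5S)-enone 10; should the facial sense be the reverse, the (2R,5R)-auxiliary is used with no other change.

Step 1
Reactants: 1 (3E)-4-methoxybut-3-en-2-one; 2 (2S,5S)-2,5-diphenylpyrrolidine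
Product: 3 (3E)-4-[(2S,5S)-2,5-diphenylpyrrolidin-1-yl]but-3-en-2-one
Conditions: MeOH, rt
Reagents that add atoms: none
Why: Addition–elimination of the secondary amine on the β-methoxy enone should give the vinylogous amide without touching the two benzylic stereocentres.

Step 2
Reactants: 3 (3E)-4-[(2S,5S)-2,5-diphenylpyrrolidin-1-yl]but-3-en-2-one
Product: 4 (2S,5S)-1-[(1E)-3-{[tert-butyl(dimethyl)silyl]oxy}buta-1,3-dien-1-yl]-2,5-diphenylpyrrolidine
Conditions: KHMDS, THF, −78 °C; TBSCl, −78 °C → rt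
Reagents that add atoms: tert-butyldimethylsilyl chloride, CC(C)(C)[Si](C)(C)Cl
Why: Kinetic enolisation of the methyl ketone and O-silylation should give the 1-amino-3-siloxy diene.

Step 3
Reactants: 5 pent-4-enal; 6 2-(triphenyl-λ5-phosphanylidene)propanal
Product: 7 (2E)-2-methylhepta-2,6-dienal
Conditions: PhMe, 90 °C
Reagents that add atoms: none
Why: Wittig olefination with the stabilised ylide should give the (E)-trisubstituted enal, whose geometry later fixes the cis relation of the C4 methyl and the C5 chain.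

Step 4
Reactants: 4 (2S,5S)-1-[(1E)-3-{[tert-butyl(dimethyl)silyl]oxy}buta-1,3-dien-1-yl]-2,5-diphenylpyrrolidine; 7 (2E)-2-methylhepta-2,6-dienal
Product: 10 (4R,5S)-5-(but-3-en-1-yl)-4-(hydroxymethyl)-4-methylcyclohex-2-en-1-one, via cycloadduct aldehyde 8 (not isolated), via amino alcohol 9 (not isolated)
Conditions: PhMe, rt → 50 °C; LiAlH4, Et2O, −78 → 0 °C, aqueous quench; 10% aq HF, MeCN, rt
Reagents that add atoms: none
Why: Diels–Alder reaction of the enal with the aminosiloxy diene (amino terminus to the α-carbon) is suprafacial on the dienophile, so the C4 methyl and the C5 butenyl chain should stay cis, while the C2-symmetric pyrrolidine shields one diene face and sets both centres absolutely; LiAlH4 then reduces the aldehyde and HF hydrolyses the silyl enol ether with β-elimination of the amine.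

Step 5
Reactants: 10 (4R,5S)-5-(but-3-en-1-yl)-4-(hydroxymethyl)-4-methylcyclohex-2-en-1-one
Product: 11 (4R,5S)-4-[(benzyloxy)methyl]-5-(but-3-en-1-yl)-4-methylcyclohex-2-en-1-one
Conditions: BnOC(=NH)CCl3, TfOH (cat.), CH2Cl2–cyclohexane, 0 °C → rt
Reagents that add atoms: benzyl 2,2,2-trichloroacetimidate, ClC(Cl)(Cl)C(=N)OCc1ccccc1
Why: Acid-catalysed imidate benzylation should protect the neopentyl alcohol without enolising the enone.

Step 6
Reactants: 11 (4R,5S)-4-[(benzyloxy)methyl]-5-(but-3-en-1-yl)-4-methylcyclohex-2-en-1-one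
Product: 12 (4S,5S)-4-[(benzyloxy)methyl]-5-(but-3-en-1-yl)-4,6-dimethylcyclohex-2-en-1-one (C6 epimers; the C4 descriptor changes only through CIP ranking)
Conditions: LDA, THF, −78 °C; MeI, −78 → −30 °C
Reagents that add atoms: iodomethane, CI
Why: Kinetic α′-deprotonation of the enone (the γ-position is quaternary) and C-methylation of the enolate should install the future C10 methyl; the C6 configuration is irrelevant because the centre is enolised again in step 7.

Step 7
Reactants: 12 (4S,5S)-4-[(benzyloxy)methyl]-5-(but-3-en-1-yl)-4,6-dimethylcyclohex-2-en-1-one; 13 (E)-1,2-bis(phenylsulfonyl)ethene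
Product: 14 (4S,5R,6R)-4-[(benzyloxy)methyl]-5-(but-3-en-1-yl)-4,6-dimethyl-6-[(E)-2-(phenylsulfonyl)ethenyl]cyclohex-2-en-1-one
Conditions: LDA, THF–DMPU, −78 °C; 13, −78 → 0 °C
Reagents that add atoms: none
Why: Conjugate addition–elimination (vinylic substitution) of the fully substituted enolate on the bis-sulfone expels benzenesulfinate and should give the (E)-vinyl sulfone, the electrophile entering anti to the vicinal C5 chain so that at the new quaternary C10 the alkenyl group is trans and the methyl cis to that chain.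

Step 8
Reactants: 14 (4S,5R,6R)-4-[(benzyloxy)methyl]-5-(but-3-en-1-yl)-4,6-dimethyl-6-[(E)-2-(phenylsulfonyl)ethenyl]cyclohex-2-en-1-one
Product: 17 (3R,4S,5S)-5-[(benzyloxy)methyl]-4-(but-3-en-1-yl)-3,5-dimethyl-3-[(E)-2-(phenylsulfonyl)ethenyl]cyclohex-1-ene, via tosylhydrazone 15 (not isolated), via allylic tosylhydrazine 16 (not isolated)
Conditions: TsNHNH2, AcOH (cat.), EtOH, 60 °C; catecholborane, CHCl3, 0 °C; NaOAc·3H2O, 60 °C
Reagents that add atoms: none
Why: Reductive deoxygenation of the α,β-unsaturated tosylhydrazone (1,2-hydride delivery, loss of sulfinate, then retro-ene loss of N2 from the allylic diazene) should remove the C1 oxygen and move the ring alkene to C1=C2; no stereocentre is involved and the vinyl sulfone and terminal alkene are inert to catecholborane at 0 °C.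

Step 9
Reactants: 17 (3R,4S,5S)-5-[(benzyloxy)methyl]-4-(but-3-en-1-yl)-3,5-dimethyl-3-[(E)-2-(phenylsulfonyl)ethenyl]cyclohex-1-ene
Product: 18 4-{(1S,2R,6S)-6-[(benzyloxy)methyl]-2,6-dimethyl-2-[(E)-2-(phenylsulfonyl)ethenyl]cyclohex-3-en-1-yl}butan-2-one
Conditions: PdCl2 (cat.), CuCl, O2 (1 atm), DMF–H2O, rt
Reagents that add atoms: water, O
Why: Tsuji–Wacker oxidation should convert only the terminal alkene into the C8 methyl ketone, since the hindered ring alkene and the electron-poor vinyl sulfone do not undergo hydroxypalladation under these conditions.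

Step 10
Reactants: 18 4-{(1S,2R,6S)-6-[(benzyloxy)methyl]-2,6-dimethyl-2-[(E)-2-(phenylsulfonyl)ethenyl]cyclohex-3-en-1-yl}butan-2-one
Product: 19 (1S,2S,4aS,5S,8aR)-5-[(benzyloxy)methyl]-2,5,8a-trimethyl-1-[(phenylsulfonyl)methyl]-1,2,3,4,4a,5,6,8a-octahydronaphthalen-2-ol
Conditions: SmI2, HMPA, t-BuOH, THF, −78 °C
Reagents that add atoms: none
Why: Single-electron reduction of the methyl ketone gives a samarium ketyl whose nucleophilic C8 radical adds to C9, the electrophilic β-carbon of the vinyl sulfone, so two carbons of like acceptor polarity are joined; the α-sulfonyl radical is then reduced by a second SmI2 and protonated by t-BuOH. The closest known reaction type is the SmI2 ketyl–olefin reductive cyclisation of ketones onto electron-poor alkenes. Ring B closes in the 6-exo-trig mode through a chair transition state in which the trans-diequatorial C5 and C10 arms of ring A give the trans-decalin. C9 is set by the alkene taking the pseudo-equatorial position (H9 axial, anti to the axial C10 methyl), which is control by C10 and C5; C8 is set by the bulky HMPA-solvated O–Sm group taking the equatorial site anti to the sulfonylmethyl arm, which leaves the C8 methyl axial. The step needs addition to the vinyl sulfone in preference to the C1=C2 ring alkene and to simple ketone reduction, and this is secured by the polarity match of ketyl and vinyl sulfone and by the preorganised 1,2-trans arms. The benzyl ether and the alkyl sulfone formed should survive at −78 °C.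

Step 11
Reactants: 20 (4R)-4-methyloxolan-2-one
Product: 22 ethyl (3R)-4-iodo-3-methylbutanoate, via silyl ester 21 (not isolated)
Conditions: TMSI, CH2Cl2, rt; EtOH, rt
Reagents that add atoms: iodotrimethylsilane, C[Si](C)(C)I; ethanol, CCO
Why: Silyl-activated SN2 opening of the lactone at its OCH2 carbon by iodide, then ethanolysis of the silyl ester, should give the iodo ester with the stereocentre untouched.

Step 12
Reactants: 22 ethyl (3R)-4-iodo-3-methylbutanoate
Product: 23 (3R)-4-iodo-3-methylbutan-1-ol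
Conditions: DIBAL-H, CH2Cl2, −78 → 0 °C; aq Rochelle salt
Reagents that add atoms: none
Why: Hydride reduction of the ester should give the primary alcohol while the primary iodide is inert to DIBAL-H at low temperature.

Step 13
Reactants: 23 (3R)-4-iodo-3-methylbutan-1-ol
Product: 24 tert-butyl{[(3R)-4-iodo-3-methylbutyl]oxy}dimethylsilane
Conditions: TBSCl, imidazole, CH2Cl2, 0 °C
Reagents that add atoms: tert-butyldimethylsilyl chloride, CC(C)(C)[Si](C)(C)Cl
Why: Immediate silylation should protect the alcohol before it can close to 3-methyltetrahydrofuran by displacing iodide.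

Step 14
Reactants: 19 (1S,2S,4aS,5S,8aR)-5-[(benzyloxy)methyl]-2,5,8a-trimethyl-1-[(phenylsulfonyl)methyl]-1,2,3,4,4a,5,6,8a-octahydronaphthalen-2-ol; 24 tert-butyl{[(3R)-4-iodo-3-methylbutyl]oxy}dimethylsilane
Product: 25 (4S,5S,8S,9S,10R,13R)-18-(benzyloxy)-15-{[tert-butyl(dimethyl)silyl]oxy}-11-(phenylsulfonyl)labd-1-en-8-ol (C11 epimers)
Conditions: n-BuLi (2.2 equiv), THF–HMPA, −78 °C; 24, −78 → 0 °C
Reagents that add atoms: none
Why: SN2 alkylation of the α-sulfonyl carbanion of the O,C-dianion by the primary iodide should form C11–C12 and bring in the bought C13 centre; the C11 configuration is irrelevant.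

Step 15
Reactants: 25 (4S,5S,8S,9S,10R,13R)-18-(benzyloxy)-15-{[tert-butyl(dimethyl)silyl]oxy}-11-(phenylsulfonyl)labd-1-en-8-ol
Product: 26 (4S,5S,8S,9S,10R,13S)-18-(benzyloxy)-15-{[tert-butyl(dimethyl)silyl]oxy}labd-1-en-8-ol
Conditions: Na(Hg), Na2HPO4, MeOH–THF, −20 °C → rt
Reagents that add atoms: none
Why: Reductive desulfonylation should remove the activating group and leave C11 as CH2 (the C13 descriptor changes only through CIP ranking).

Step 16
Reactants: 26 (4S,5S,8S,9S,10R,13S)-18-(benzyloxy)-15-{[tert-butyl(dimethyl)silyl]oxy}labd-1-en-8-ol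
Product: 27 (4S,5S,8S,9S,10R,13S)-15-{[tert-butyl(dimethyl)silyl]oxy}labdane-8,18-diol
Conditions: H2 (1 atm), Pd(OH)2/C, EtOAc, rt
Reagents that add atoms: none
Why: Catalytic hydrogenation should saturate C1=C2 (no new stereocentre) and cleave the benzyl ether in one operation, while the silyl ether and the tertiary alcohol survive in a neutral aprotic solvent.

Step 17
Reactants: 27 (4S,5S,8S,9S,10R,13S)-15-{[tert-butyl(dimethyl)silyl]oxy}labdane-8,18-diol; 28 3-methylbut-2-enoic acid
Product: 29 (4S,5S,8S,9S,10R,13S)-15-{[tert-butyl(dimethyl)silyl]oxy}-8-hydroxylabdan-18-yl 3-methylbut-2-enoate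
Conditions: DCC, DMAP, CH2Cl2, 0 °C → rt
Reagents that add atoms: none
Why: Steglich esterification should acylate the primary C18 hydroxyl only, the tertiary C8 hydroxyl being too hindered, and the carbodiimide route avoids the vinylketene pathway that deconjugates the acid chloride.

Step 18
Reactants: 29 (4S,5S,8S,9S,10R,13S)-15-{[tert-butyl(dimethyl)silyl]oxy}-8-hydroxylabdan-18-yl 3-methylbut-2-enoate
Product: 30 (4S,5S,8S,9S,10R,13S)-8,15-dihydroxylabdan-18-yl 3-methylbut-2-enoate
Conditions: HF·pyridine, THF, 0 °C → rt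
Reagents that add atoms: none
Why: Fluoride-mediated cleavage of the primary silyl ether under mildly acidic conditions should leave the enoate and the tertiary alcohol intact.

Step 19
Reactants: 30 (4S,5S,8S,9S,10R,13S)-8,15-dihydroxylabdan-18-yl 3-methylbut-2-enoate; 31 2,2-dimethyl-1,3-dioxane-4,6-dione
Product: 32 3-{[(4S,5S,8S,9S,10R,13S)-8-hydroxy-18-[(3-methylbut-2-enoyl)oxy]labdan-15-yl]oxy}-3-oxopropanoic acid
Conditions: PhMe, 90 °C
Reagents that add atoms: none
Why: Acylation of the primary alcohol by the cyclic acylal with loss of acetone should give the malonic acid half ester directly, the tertiary alcohol being unreactive.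

**Compound list**
1 | (3E)-4-methoxybut-3-en-2-one | CO/C=C/C(C)=O | starting material
2 | (2S,5S)-2,5-diphenylpyrrolidine | N1[C@H](c2ccccc2)CC[C@H]1c1ccccc1 | starting material
3 | (3E)-4-[(2S,5S)-2,5-diphenylpyrrolidin-1-yl]but-3-en-2-one | CC(=O)/C=C/N1[C@H](c2ccccc2)CC[C@H]1c1ccccc1 | intermediate
4 | (2S,5S)-1-[(1E)-3-{[tert-butyl(dimethyl)silyl]oxy}buta-1,3-dien-1-yl]-2,5-diphenylpyrrolidine | C=C(O[Si](C)(C)C(C)(C)C)/C=C/N1[C@H](c2ccccc2)CC[C@H]1c1ccccc1 | intermediate
5 | pent-4-enal | C=CCCC=O | starting material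
6 | 2-(triphenyl-λ5-phosphanylidene)propanal | CC(C=O)=P(c1ccccc1)(c1ccccc1)c1ccccc1 | starting material
7 | (2E)-2-methylhepta-2,6-dienal | C=CCC/C=C(\C)C=O | intermediate
8 | cycloadduct aldehyde: 6-(but-3-en-1-yl)-4-{[tert-butyl(dimethyl)silyl]oxy}-2-[(2S,5S)-2,5-diphenylpyrrolidin-1-yl]-1-methylcyclohex-3-ene-1-carbaldehyde (endo adduct, amino group cis to CHO, methyl cis to butenyl) | O=C[C@@]1(C)[C@@H](N2[C@H](c3ccccc3)CC[C@H]2c2ccccc2)C=C(O[Si](C)(C)C(C)(C)C)C[C@@H]1CCC=C | intermediate
9 | amino alcohol: the primary alcohol obtained from 8 by reduction of the formyl group | OC[C@@]1(C)[C@@H](N2[C@H](c3ccccc3)CC[C@H]2c2ccccc2)C=C(O[Si](C)(C)C(C)(C)C)C[C@@H]1CCC=C | intermediate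
10 | (4R,5S)-5-(but-3-en-1-yl)-4-(hydroxymethyl)-4-methylcyclohex-2-en-1-one | OC[C@@]1(C)C=CC(=O)C[C@@H]1CCC=C | intermediate
11 | (4R,5S)-4-[(benzyloxy)methyl]-5-(but-3-en-1-yl)-4-methylcyclohex-2-en-1-one | c1ccccc1COC[C@@]1(C)C=CC(=O)C[C@@H]1CCC=C | intermediate
12 | (4S,5S)-4-[(benzyloxy)methyl]-5-(but-3-en-1-yl)-4,6-dimethylcyclohex-2-en-1-one (C6 epimers) | c1ccccc1COC[C@@]1(C)C=CC(=O)C(C)[C@@H]1CCC=C | intermediate
13 | (E)-1,2-bis(phenylsulfonyl)ethene | O=S(=O)(/C=C/S(=O)(=O)c1ccccc1)c1ccccc1 | starting material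
14 | (4S,5R,6R)-4-[(benzyloxy)methyl]-5-(but-3-en-1-yl)-4,6-dimethyl-6-[(E)-2-(phenylsulfonyl)ethenyl]cyclohex-2-en-1-one | c1ccccc1COC[C@@]1(C)C=CC(=O)[C@](/C=C/S(=O)(=O)c2ccccc2)(C)[C@@H]1CCC=C | intermediate
15 | tosylhydrazone of 14 (N′-cyclohexenylidene-4-methylbenzenesulfonohydrazide, ring centres as in 14) | c1ccccc1COC[C@@]1(C)C=CC(=NNS(=O)(=O)c2ccc(C)cc2)[C@](/C=C/S(=O)(=O)c2ccccc2)(C)[C@@H]1CCC=C | intermediate
16 | allylic tosylhydrazine from 1,2-reduction of 15 (N-boryl derivative in the flask; new centre undefined) | c1ccccc1COC[C@@]1(C)C=CC(NNS(=O)(=O)c2ccc(C)cc2)[C@](/C=C/S(=O)(=O)c2ccccc2)(C)[C@@H]1CCC=C | intermediate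
17 | (3R,4S,5S)-5-[(benzyloxy)methyl]-4-(but-3-en-1-yl)-3,5-dimethyl-3-[(E)-2-(phenylsulfonyl)ethenyl]cyclohex-1-ene | c1ccccc1COC[C@@]1(C)CC=C[C@](/C=C/S(=O)(=O)c2ccccc2)(C)[C@@H]1CCC=C | intermediate
18 | 4-{(1S,2R,6S)-6-[(benzyloxy)methyl]-2,6-dimethyl-2-[(E)-2-(phenylsulfonyl)ethenyl]cyclohex-3-en-1-yl}butan-2-one | c1ccccc1COC[C@@]1(C)CC=C[C@](/C=C/S(=O)(=O)c2ccccc2)(C)[C@@H]1CCC(C)=O | intermediate
19 | (1S,2S,4aS,5S,8aR)-5-[(benzyloxy)methyl]-2,5,8a-trimethyl-1-[(phenylsulfonyl)methyl]-1,2,3,4,4a,5,6,8a-octahydronaphthalen-2-ol | c1ccccc1COC[C@@]1(C)CC=C[C@]2(C)[C@@H]1CC[C@](C)(O)[C@H]2CS(=O)(=O)c1ccccc1 | intermediate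
20 | (4R)-4-methyloxolan-2-one | C[C@H]1COC(=O)C1 | starting material
21 | trimethylsilyl (3R)-4-iodo-3-methylbutanoate | C[C@H](CC(=O)O[Si](C)(C)C)CI | intermediate
22 | ethyl (3R)-4-iodo-3-methylbutanoate | C[C@H](CC(=O)OCC)CI | intermediate
23 | (3R)-4-iodo-3-methylbutan-1-ol | C[C@H](CCO)CI | intermediate
24 | tert-butyl{[(3R)-4-iodo-3-methylbutyl]oxy}dimethylsilane | C[C@H](CCO[Si](C)(C)C(C)(C)C)CI | intermediate
25 | (4S,5S,8S,9S,10R,13R)-18-(benzyloxy)-15-{[tert-butyl(dimethyl)silyl]oxy}-11-(phenylsulfonyl)labd-1-en-8-ol (C11 epimers) | c1ccccc1COC[C@@]1(C)CC=C[C@]2(C)[C@@H]1CC[C@](C)(O)[C@H]2C(S(=O)(=O)c1ccccc1)C[C@H](C)CCO[Si](C)(C)C(C)(C)C | intermediate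
26 | (4S,5S,8S,9S,10R,13S)-18-(benzyloxy)-15-{[tert-butyl(dimethyl)silyl]oxy}labd-1-en-8-ol | c1ccccc1COC[C@@]1(C)CC=C[C@]2(C)[C@@H]1CC[C@](C)(O)[C@H]2CC[C@H](C)CCO[Si](C)(C)C(C)(C)C | intermediate
27 | (4S,5S,8S,9S,10R,13S)-15-{[tert-butyl(dimethyl)silyl]oxy}labdane-8,18-diol | OC[C@@]1(C)CCC[C@]2(C)[C@@H]1CC[C@](C)(O)[C@H]2CC[C@H](C)CCO[Si](C)(C)C(C)(C)C | intermediate
28 | 3-methylbut-2-enoic acid | CC(C)=CC(=O)O | starting material
29 | (4S,5S,8S,9S,10R,13S)-15-{[tert-butyl(dimethyl)silyl]oxy}-8-hydroxylabdan-18-yl 3-methylbut-2-enoate | CC(C)=CC(=O)OC[C@@]1(C)CCC[C@]2(C)[C@@H]1CC[C@](C)(O)[C@H]2CC[C@H](C)CCO[Si](C)(C)C(C)(C)C | intermediate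
30 | (4S,5S,8S,9S,10R,13S)-8,15-dihydroxylabdan-18-yl 3-methylbut-2-enoate | CC(C)=CC(=O)OC[C@@]1(C)CCC[C@]2(C)[C@@H]1CC[C@](C)(O)[C@H]2CC[C@H](C)CCO | intermediate
31 | 2,2-dimethyl-1,3-dioxane-4,6-dione | CC1(C)OC(=O)CC(=O)O1 | starting material
32 | 3-{[(4S,5S,8S,9S,10R,13S)-8-hydroxy-18-[(3-methylbut-2-enoyl)oxy]labdan-15-yl]oxy}-3-oxopropanoic acid | CC(C)=CC(=O)OC[C@@]1(C)CCC[C@]2(C)[C@@H]1CC[C@](C)(O)[C@H]2CC[C@H](C)CCOC(=O)CC(=O)O | target

**Step count**
Total: 19 steps. Longest linear sequence: 15 steps (steps 1, 2, 4–10, 14–19).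

**Steps most likely to fail**

Step 7. The hindered, fully substituted enolate may react at oxygen or simply transfer a proton instead of forming the C9–C10 bond, and facial control by the C5 chain may be incomplete. The fallback sets out from 12 and comes back at 14. The lithium enolate of 12 is added to (phenylsulfanyl)acetaldehyde in an aldol reaction to give the β-hydroxy sulfide F1. Oxidation at sulfur (H2O2, ammonium molybdate) gives the β-hydroxy sulfone F2. Mesylation (MsCl, Et3N) gives the mesylate F3, and E1cB elimination with DBU gives 14.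

Step 14. SN2 displacement at the β-branched iodide by the hindered carbanion may be so slow that proton transfer and loss of HI from the iodide take over. The fallback sets out from 19 and 24 and comes back at 27. Iodide 24 is oxidised (Me3NO, DMSO, Kornblum-type) to (2R)-4-{[tert-butyl(dimethyl)silyl]oxy}-2-methylbutanal F4. The dianion of 19 is added to F4 and the new alkoxide is trapped with BzCl to give the β-benzoyloxy sulfone F5. Julia–Lythgoe elimination with Na(Hg) gives the labda-1,11-diene F6. Hydrogenation under the conditions of step 16 saturates both alkenes and cleaves the benzyl ether to give 27.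

Step 10. Electron transfer may end in simple reduction (ketone to secondary alcohol, or C–S cleavage of the vinyl sulfone) before the ring closes, or the facial selectivity at C8 may be poor. The fallback sets out from 18 and comes back at 19. Kinetic enolisation of the methyl group (LiHMDS, TBSCl, −78 °C) gives the silyl enol ether F7. Hydrogen-atom transfer from an iron hydride (Fe(acac)3, PhSiH3, EtOH, 60 °C) to the enol ether gives a tertiary α-silyloxy radical at C8, which closes ring B 6-exo on the vinyl sulfone to give the silyl ether F8. HF·pyridine then frees the tertiary alcohol 19.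

**Further compounds**
F1 | step 7 | β-hydroxy sulfide: 4-[(benzyloxy)methyl]-5-(but-3-en-1-yl)-6-[1-hydroxy-2-(phenylsulfanyl)ethyl]-4,6-dimethylcyclohex-2-en-1-one (ring centres as in 14, carbinol centre undefined) | c1ccccc1COC[C@@]1(C)C=CC(=O)[C@](C(O)CSc2ccccc2)(C)[C@@H]1CCC=C
F2 | step 7 | β-hydroxy sulfone: 4-[(benzyloxy)methyl]-5-(but-3-en-1-yl)-6-[1-hydroxy-2-(phenylsulfonyl)ethyl]-4,6-dimethylcyclohex-2-en-1-one (ring centres as in 14) | c1ccccc1COC[C@@]1(C)C=CC(=O)[C@](C(O)CS(=O)(=O)c2ccccc2)(C)[C@@H]1CCC=C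
F3 | step 7 | mesylate: methanesulfonate ester of F2 at the secondary hydroxyl | c1ccccc1COC[C@@]1(C)C=CC(=O)[C@](C(OS(C)(=O)=O)CS(=O)(=O)c2ccccc2)(C)[C@@H]1CCC=C
F4 | step 14 | (2R)-4-{[tert-butyl(dimethyl)silyl]oxy}-2-methylbutanal | C[C@H](CCO[Si](C)(C)C(C)(C)C)C=O
F5 | step 14 | β-benzoyloxy sulfone: 12-benzoate of the 12-hydroxy analogue of 25 (ring centres and C13 as in 25, C11 and C12 epimers) | c1ccccc1COC[C@@]1(C)CC=C[C@]2(C)[C@@H]1CC[C@](C)(O)[C@H]2C(S(=O)(=O)c1ccccc1)C(OC(=O)c1ccccc1)[C@H](C)CCO[Si](C)(C)C(C)(C)C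
F6 | step 14 | (4S,5S,8S,9S,10R,13R)-18-(benzyloxy)-15-{[tert-butyl(dimethyl)silyl]oxy}labda-1,11-dien-8-ol (11E/Z) | c1ccccc1COC[C@@]1(C)CC=C[C@]2(C)[C@@H]1CC[C@](C)(O)[C@H]2C=C[C@H](C)CCO[Si](C)(C)C(C)(C)C
F7 | step 10 | silyl enol ether: tert-butyl[(4-{(1S,2R,6S)-6-[(benzyloxy)methyl]-2,6-dimethyl-2-[(E)-2-(phenylsulfonyl)ethenyl]cyclohex-3-en-1-yl}but-1-en-2-yl)oxy]dimethylsilane | c1ccccc1COC[C@@]1(C)CC=C[C@](/C=C/S(=O)(=O)c2ccccc2)(C)[C@@H]1CCC(=C)O[Si](C)(C)C(C)(C)C
F8 | step 10 | silyl ether: tert-butyldimethylsilyl ether of 19 at the tertiary hydroxyl | c1ccccc1COC[C@@]1(C)CC=C[C@]2(C)[C@@H]1CC[C@](C)(O[Si](C)(C)C(C)(C)C)[C@H]2CS(=O)(=O)c1ccccc1
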